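**Assumption:** the target SMILES contains no stereocentre and no stereogenic double bond, so the compound is achiral and no asymmetric step is needed. Compound numbers follow the forward route.

**Retrosynthetic overview**
- Target ⇐ selective, chelation-directed 5-O-demethylation of the 5,7,8,2',3',4',5'-heptamethoxyflavone.
- Flavone ⇐ I2/DMSO oxidative cyclisation of a 2'-hydroxychalcone; the pyranone ring is the only ring built and is formed last, both benzene rings are bought.
- Chalcone ⇐ intermolecular Claisen–Schmidt aldol condensation (Cα–Cβ bond) of 2-hydroxy-3,4,6-trimethoxyacetophenone with 2,3,4,5-tetramethoxybenzaldehyde.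
- A-ring ketone ⇐ 3,4,5-trimethoxyphenol (O-methylation, then Friedel–Crafts acetylation with ortho-demethylation).
- B-ring aldehyde ⇐ 2,3,4-trimethoxybenzaldehyde (Dakin oxidation, O-methylation, Vilsmeier formylation).

**Route**

Step 1
Reactants: 1 3,4,5-trimethoxyphenol
Product: 2 1,2,3,5-tetramethoxybenzene
Conditions: MeI (1.5 equiv), K2CO3 (2 equiv), acetone, reflux, 12 h
Reagents that add atoms: iodomethane CI
Why: Williamson O-methylation (SN2) of the only phenol has no competing site and forms no stereocentre.

Step 2
Reactants: 2 1,2,3,5-tetramethoxybenzene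
Product: 4 2-hydroxy-3,4,6-trimethoxyacetophenone, via 2,3,4,6-tetramethoxyacetophenone 3 (not isolated)
Conditions: AcCl (1.3 equiv), AlCl3 (2.5 equiv), Et2O, 0 °C → rt, 24 h; then ice/2 M HCl
Reagents that add atoms: acetyl chloride CC(Cl)=O
Why: Friedel–Crafts acylation can only enter one of the two equivalent free positions (each flanked by two methoxy groups and para to a third), and the excess AlCl3 then performs a carbonyl-assisted ortho-demethylation of the methoxy group squeezed between the acetyl group and the 3-OMe, stopping at the hydrogen-bonded mono-phenol in ether.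

Step 3
Reactants: 5 2,3,4-trimethoxybenzaldehyde
Product: 7 2,3,4-trimethoxyphenol, via 2,3,4-trimethoxyphenyl formate 6 (not isolated)
Conditions: 30% H2O2 (1.3 equiv), H2SO4 (cat.), MeOH, rt, 24 h
Reagents that add atoms: hydrogen peroxide OO
Why: Dakin (Baeyer–Villiger-type) oxidation works because the electron-rich aryl group with ortho and para methoxy donors migrates to oxygen, and the aryl formate is methanolysed in the same acidic methanol.

Step 4
Reactants: 7 2,3,4-trimethoxyphenol
Product: 8 1,2,3,4-tetramethoxybenzene
Conditions: MeI (1.5 equiv), K2CO3 (2 equiv), acetone, reflux, 12 h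
Reagents that add atoms: iodomethane CI
Why: Williamson O-methylation (SN2) of the single phenol is unambiguous.

Step 5
Reactants: 8 1,2,3,4-tetramethoxybenzene
Product: 10 2,3,4,5-tetramethoxybenzaldehyde, via N,N-dimethyl(2,3,4,5-tetramethoxybenzylidene)iminium chloride 9 (not isolated)
Conditions: POCl3 (2 equiv), DMF, 0 → 90 °C, 6 h; then ice-water, rt
Reagents that add atoms: N,N-dimethylformamide CN(C)C=O; water O
Why: Vilsmeier–Haack formylation puts the chloroiminium electrophile at C5 (C5 and C6 are equivalent, ortho to one methoxy and para to another) without any Lewis acid that could cleave ethers, and the aryl iminium salt is hydrolysed on work-up.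

Step 6
Reactants: 4 2-hydroxy-3,4,6-trimethoxyacetophenone; 10 2,3,4,5-tetramethoxybenzaldehyde
Product: 12 (E)-1-(2-hydroxy-3,4,6-trimethoxyphenyl)-3-(2,3,4,5-tetramethoxyphenyl)prop-2-en-1-one, via racemic aldol β-hydroxy ketone 11 (not isolated)
Conditions: 50% aq KOH (10 equiv), EtOH, N2, rt, 48–72 h; then 2 M HCl to pH 3
Reagents that add atoms: none
Why: Claisen–Schmidt crossed aldol condensation is clean because the methyl ketone is the only enolisable partner and the aldehyde the only good acceptor, and E1cB dehydration removes the transient carbinol stereocentre to give the thermodynamically favoured E-enone.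

Step 7
Reactants: 12 (E)-1-(2-hydroxy-3,4,6-trimethoxyphenyl)-3-(2,3,4,5-tetramethoxyphenyl)prop-2-en-1-one
Product: 14 5,7,8-trimethoxy-2-(2,3,4,5-tetramethoxyphenyl)-4H-chromen-4-one, via racemic flavanone 13 (not isolated)
Conditions: I2 (10 mol%), DMSO, 130 °C, 4 h
Reagents that add atoms: none
Why: Oxidative cyclisation (intramolecular oxa-Michael addition of the only free phenol, then iodine-mediated α-iodination and HI elimination, with DMSO re-oxidising HI to I2) gives the aromatic pyranone, so the transient C2 stereocentre is lost.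

Step 8
Reactants: 14 5,7,8-trimethoxy-2-(2,3,4,5-tetramethoxyphenyl)-4H-chromen-4-one
Product: 15 5-hydroxy-7,8-dimethoxy-2-(2,3,4,5-tetramethoxyphenyl)-4H-chromen-4-one (target, CNP0509136.0)
Conditions: BCl3 (1 M in CH2Cl2, 1.5 equiv), CH2Cl2, −78 → 0 °C, 2 h; then ice/1 M HCl
Reagents that add atoms: none
Why: Chelation-directed Lewis-acid ether cleavage removes only the 5-methyl group, because only the 5-OMe oxygen can bind boron together with the peri C4 carbonyl in a six-membered chelate, while the six other methoxy groups cannot and survive at low temperature.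

**Compound list**
1 | 3,4,5-trimethoxyphenol | COc1cc(O)cc(OC)c1OC | starting material
2 | 1,2,3,5-tetramethoxybenzene | COc1cc(OC)c(OC)c(OC)c1 | intermediate
3 | 2,3,4,6-tetramethoxyacetophenone (not isolated) | CC(=O)c1c(OC)cc(OC)c(OC)c1OC | intermediate
4 | 2-hydroxy-3,4,6-trimethoxyacetophenone | CC(=O)c1c(OC)cc(OC)c(OC)c1O | intermediate
5 | 2,3,4-trimethoxybenzaldehyde | COc1ccc(C=O)c(OC)c1OC | starting material
6 | 2,3,4-trimethoxyphenyl formate (not isolated) | COc1ccc(OC=O)c(OC)c1OC | intermediate
7 | 2,3,4-trimethoxyphenol | COc1ccc(O)c(OC)c1OC | intermediate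
8 | 1,2,3,4-tetramethoxybenzene | COc1ccc(OC)c(OC)c1OC | intermediate
9 | N,N-dimethyl(2,3,4,5-tetramethoxybenzylidene)iminium chloride (not isolated) | C[N+](C)=Cc1cc(OC)c(OC)c(OC)c1OC.[Cl-] | intermediate
10 | 2,3,4,5-tetramethoxybenzaldehyde | COc1cc(C=O)c(OC)c(OC)c1OC | intermediate
11 | 3-hydroxy-1-(2-hydroxy-3,4,6-trimethoxyphenyl)-3-(2,3,4,5-tetramethoxyphenyl)propan-1-one, racemic (not isolated) | COc1cc(C(O)CC(=O)c2c(OC)cc(OC)c(OC)c2O)c(OC)c(OC)c1OC | intermediate
12 | (E)-1-(2-hydroxy-3,4,6-trimethoxyphenyl)-3-(2,3,4,5-tetramethoxyphenyl)prop-2-en-1-one | COc1cc(/C=C/C(=O)c2c(OC)cc(OC)c(OC)c2O)c(OC)c(OC)c1OC | intermediate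
13 | 5,7,8-trimethoxy-2-(2,3,4,5-tetramethoxyphenyl)chroman-4-one, racemic (not isolated) | COc1cc(C2CC(=O)c3c(OC)cc(OC)c(OC)c3O2)c(OC)c(OC)c1OC | intermediate
14 | 5,7,8-trimethoxy-2-(2,3,4,5-tetramethoxyphenyl)-4H-chromen-4-one | COc1cc(-c2cc(=O)c3c(OC)cc(OC)c(OC)c3o2)c(OC)c(OC)c1OC | intermediate
15 | 5-hydroxy-7,8-dimethoxy-2-(2,3,4,5-tetramethoxyphenyl)-4H-chromen-4-one | COc1cc(-c2cc(=O)c3c(O)cc(OC)c(OC)c3o2)c(OC)c(OC)c1OC | target

**Totals**
Total step count: 8. Longest linear sequence: 6 steps (5 → 7 → 8 → 10 → 12 → 14 → 15, steps 3–8). The A-ring branch (steps 1–2) joins at step 6.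

**Three steps most likely to fail, with fallbacks**

Step 2 (tandem acylation and regioselective mono-demethylation; risks are over-demethylation to the 2,6-diol or incomplete cleavage). The fallback sets out from 2 and comes back at 4. It makes the C–C bond without a Lewis acid by directed ortho-metalation: n-BuLi/TMEDA in THF at 0 °C removes the proton between two methoxy groups of 2 to give 2,3,4,6-tetramethoxyphenyllithium F1. F1 is acylated with N-methoxy-N-methylacetamide (Weinreb amide, no over-addition) and the tetramethoxy ketone 3 is isolated after an aqueous HCl quench. A separate, titrated cleavage (BCl3 1.05 equiv, CH2Cl2, −78 °C) then removes the crowded 2-methyl group of 3 to give 4, with the extent of demethylation controlled by stoichiometry and temperature.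

Step 6 (aldol condensation between a di-ortho-substituted ketone and an electron-rich, ortho-substituted aldehyde; risk is slow or incomplete reaction). The fallback sets out from 10, uses 4 as the partner, and comes back at 14, so it also bypasses step 7. Pinnick oxidation of 10 (NaClO2, NaH2PO4, 2-methyl-2-butene, t-BuOH/H2O) gives 2,3,4,5-tetramethoxybenzoic acid F2. Oxalyl chloride with catalytic DMF in CH2Cl2 converts it into 2,3,4,5-tetramethoxybenzoyl chloride F3. The lithium dianion of 4 (LiHMDS 3.5 equiv, THF, −78 °C) is C-acylated by F3 in an intermolecular crossed Claisen condensation, giving 1-(2-hydroxy-3,4,6-trimethoxyphenyl)-3-(2,3,4,5-tetramethoxyphenyl)propane-1,3-dione F4. Cyclodehydration with catalytic H2SO4 in AcOH at 95 °C closes the pyranone through the only free phenol and gives 14.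

Step 8 (selective mono-demethylation of a heptamethyl ether; risk is competitive loss of the 8-methyl group, the next most labile ether of 5,7,8-trimethoxyflavones). The fallback sets out from 14 and comes back at 15. Instead of fighting over-cleavage it is driven on purpose: excess AlBr3 in MeCN at 50 °C followed by dilute HCl gives 5,8-dihydroxy-7-methoxy-2-(2,3,4,5-tetramethoxyphenyl)-4H-chromen-4-one F5. The methyl group is then put back only on the non-chelated 8-OH (MeI 1.05 equiv, K2CO3, acetone, N2, rt). The 5-OH stays free because it is locked in the hydrogen bond to the C4 carbonyl, so the product is 15.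

**Further compounds**
F1 | step 2 | 2,3,4,6-tetramethoxyphenyllithium | [Li]c1c(OC)cc(OC)c(OC)c1OC
F2 | step 6 | 2,3,4,5-tetramethoxybenzoic acid | COc1cc(C(=O)O)c(OC)c(OC)c1OC
F3 | step 6 | 2,3,4,5-tetramethoxybenzoyl chloride | COc1cc(C(=O)Cl)c(OC)c(OC)c1OC
F4 | step 6 | 1-(2-hydroxy-3,4,6-trimethoxyphenyl)-3-(2,3,4,5-tetramethoxyphenyl)propane-1,3-dione | COc1cc(C(=O)CC(=O)c2c(OC)cc(OC)c(OC)c2O)c(OC)c(OC)c1OC
F5 | step 8 | 5,8-dihydroxy-7-methoxy-2-(2,3,4,5-tetramethoxyphenyl)-4H-chromen-4-one | COc1cc(-c2cc(=O)c3c(O)cc(OC)c(O)c3o2)c(OC)c(OC)c1OC
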